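**Retrosynthetic overview**

1. Numbering: C1 is the carbinol carbon carrying the C17 chain, C2=C3 the ring alkene, C4 and C5 the secondary carbinols, C6 the ring methylene.
2. The strategy rests on C6H2 lying between oxygenated C5 and the fully substituted C1. With oxygen in place of C6 the ring becomes a 2-alkyl-2-hydroxy-2H-pyran (O–C1–C2=C3–C4–C5), which is what Achmatowicz oxidation of a 2-alkylfuran delivers, so C6 can be inserted last.
3. Disconnections: the C5 carbinol comes from a C5 ketone by C1–OH-directed reduction; the C1–C6 bond comes from a mercury-catalysed Ferrier-type carbocyclisation of a 6-methylidene ketopyranoside; the pyranoside comes from a furyl chlorohydrin; the two furan substituents come from two lithiations; the chain comes from 1-hexyne and 11-bromoundecan-1-ol.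
4. Ring order: furan (purchased), then the dihydropyranone ring (step 7), then the cyclohexene ring (step 13), the only carbocycle.

Key step: step 13

Assumption: hemiketal 15 is expected as a mixture of C6 epimers that converges on one methyl ketal in step 8, so its SMILES leaves that centre open; ring atoms of all intermediates are referred to by the target numbering given above.

**Route**

Step 1
Reactants: 1 1-hexyne; 2 11-bromoundecan-1-ol
Product: 4 heptadec-12-yn-1-ol, via hex-1-ynyllithium 3 (not isolated)
Conditions: 1 (2.5 equiv), n-BuLi (2.4 equiv), THF, −40 → 0 °C; then 2, DMPU, 0 °C → rt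
Reagents that add atoms: none
Why: SN2 alkylation of a lithium acetylide, in which excess hexynyllithium first converts 2 into its lithium alkoxide and then displaces the primary bromide in the dipolar cosolvent, so the hydroxyl needs no protection.

Step 2
Reactants: 4 heptadec-12-yn-1-ol
Product: 5 (E)-heptadec-12-en-1-ol
Conditions: Na, NH3(l)/THF, −33 °C; then NH4Cl
Reagents that add atoms: none
Why: Dissolving-metal reduction of an internal alkyne passes through the trans vinyl radical anion and should give only the E-alkene, the remote alkoxide being inert.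

Step 3
Reactants: 5 (E)-heptadec-12-en-1-ol
Product: 6 (E)-1-bromoheptadec-12-ene
Conditions: CBr4, PPh3, CH2Cl2, 0 °C
Reagents that add atoms: carbon tetrabromide, BrC(Br)(Br)Br
Why: Appel bromination converts the primary alcohol into the bromide under neutral conditions that leave the E-alkene untouched.

Step 4
Reactants: 6 (E)-1-bromoheptadec-12-ene; 7 furan
Product: 9 2-[(E)-heptadec-12-en-1-yl]furan, via 2-lithiofuran 8 (not isolated)
Conditions: 7 (3 equiv), n-BuLi, THF, 0 °C → rt; then 6, −78 °C → rt
Reagents that add atoms: none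
Why: α-Lithiation of furan followed by SN2 alkylation with a primary bromide is a standard entry to 2-alkylfurans, and the excess of volatile furan suppresses dialkylation.

Step 5
Reactants: 9 2-[(E)-heptadec-12-en-1-yl]furan; 10 2-chloro-N-methoxy-N-methylacetamide
Product: 12 2-chloro-1-{5-[(E)-heptadec-12-en-1-yl]furan-2-yl}ethan-1-one, via 5-lithio-2-alkylfuran 11 (not isolated)
Conditions: n-BuLi, THF, 0 °C → rt; then 10, −78 °C; aq NH4Cl
Reagents that add atoms: none
Why: The remaining α-position of the furan is lithiated selectively and acylated by the Weinreb amide, whose chelated tetrahedral intermediate prevents over-addition and keeps the C–Cl bond intact at −78 °C.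

Step 6
Reactants: 12 2-chloro-1-{5-[(E)-heptadec-12-en-1-yl]furan-2-yl}ethan-1-one
Product: 13 (1R)-2-chloro-1-{5-[(E)-heptadec-12-en-1-yl]furan-2-yl}ethan-1-ol
Conditions: RuCl(p-cymene)[(S,S)-TsDPEN] (1 mol%), HCO2H/Et3N (5:2), CH2Cl2, rt
Reagents that add atoms: none
Why: Noyori–Ikariya asymmetric transfer hydrogenation, in which the furyl ring plays the aryl role (CH/π contact with the cymene ligand), so the (S,S)-catalyst should give the carbinol that is R because CH2Cl outranks furyl; this centre is the source of all absolute configuration.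

Step 7
Reactants: 13 (1R)-2-chloro-1-{5-[(E)-heptadec-12-en-1-yl]furan-2-yl}ethan-1-ol
Product: 15 (2R)-2-(chloromethyl)-6-[(E)-heptadec-12-en-1-yl]-6-hydroxy-2H-pyran-3(6H)-one, via Z-enedione carbinol 14 (not isolated)
Conditions: NBS (1.05 equiv), NaOAc·3H2O, THF/H2O (4:1), 0 °C
Reagents that add atoms: water, O
Why: Achmatowicz rearrangement, in which NBS attacks the electron-rich 2,5-disubstituted furan far faster than the isolated chain alkene, water opens the ring to Z-enedione 14, and the carbinol oxygen closes onto the chain ketone, while acetate buffering without stronger base should spare the β-chloro ketone from elimination and C2 epimerisation.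

Step 8
Reactants: 15 (2R)-2-(chloromethyl)-6-[(E)-heptadec-12-en-1-yl]-6-hydroxy-2H-pyran-3(6H)-one
Product: 16 (2R,6R)-2-(chloromethyl)-6-[(E)-heptadec-12-en-1-yl]-6-methoxy-2H-pyran-3(6H)-one
Conditions: HC(OMe)3, BF3·OEt2 (cat.), CH2Cl2, −20 → 0 °C
Reagents that add atoms: trimethyl orthoformate, COC(OC)OC
Why: Acid-catalysed ketal exchange through the ring oxocarbenium ion is reversible and should settle on the anomer with methoxy axial (anomeric effect) and both the chain and CH2Cl equatorial, that is OMe trans to CH2Cl (6R).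

Step 9
Reactants: 16 (2R,6R)-2-(chloromethyl)-6-[(E)-heptadec-12-en-1-yl]-6-methoxy-2H-pyran-3(6H)-one
Product: 17 (2R,3R,6R)-2-(chloromethyl)-6-[(E)-heptadec-12-en-1-yl]-6-methoxy-3,6-dihydro-2H-pyran-3-ol
Conditions: NaBH4, CeCl3·7H2O, MeOH/CH2Cl2, −78 °C
Reagents that add atoms: none
Why: Luche 1,2-reduction of the enone, with hydride entering axially on the face opposite the axial anomeric methoxy group, so the new hydroxyl should be trans to CH2Cl and cis to OMe (3R); this carbon becomes C4 of the target.

Step 10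
Reactants: 17 (2R,3R,6R)-2-(chloromethyl)-6-[(E)-heptadec-12-en-1-yl]-6-methoxy-3,6-dihydro-2H-pyran-3-ol
Product: 18 tert-butyl{[(2R,3R,6R)-2-(chloromethyl)-6-[(E)-heptadec-12-en-1-yl]-6-methoxy-3,6-dihydro-2H-pyran-3-yl]oxy}dimethylsilane
Conditions: TBSCl, imidazole, DMF, rt
Reagents that add atoms: tert-butyldimethylsilyl chloride, CC(C)(C)[Si](C)(C)Cl
Why: Standard silylation of a secondary allylic alcohol under basic conditions that the methyl ketal tolerates.

Step 11
Reactants: 18 tert-butyl{[(2R,3R,6R)-2-(chloromethyl)-6-[(E)-heptadec-12-en-1-yl]-6-methoxy-3,6-dihydro-2H-pyran-3-yl]oxy}dimethylsilane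
Product: 19 tert-butyl{[(2R,3R,6R)-6-[(E)-heptadec-12-en-1-yl]-2-(iodomethyl)-6-methoxy-3,6-dihydro-2H-pyran-3-yl]oxy}dimethylsilane
Conditions: NaI (10 equiv), NaHCO3, butanone, 80 °C
Reagents that add atoms: sodium iodide, [Na+].[I-]
Why: Finkelstein halide exchange, driven by precipitation of NaCl, should give the primary iodide needed for a mild elimination, and bicarbonate keeps the medium neutral for the ketal.

Step 12
Reactants: 19 tert-butyl{[(2R,3R,6R)-6-[(E)-heptadec-12-en-1-yl]-2-(iodomethyl)-6-methoxy-3,6-dihydro-2H-pyran-3-yl]oxy}dimethylsilane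
Product: 20 tert-butyl{[(3R,6R)-6-[(E)-heptadec-12-en-1-yl]-6-methoxy-2-methylidene-3,6-dihydro-2H-pyran-3-yl]oxy}dimethylsilane
Conditions: DBU, toluene, 80 °C; chromatography on Et3N-deactivated silica
Reagents that add atoms: none
Why: E2 dehydroiodination with the non-nucleophilic amidine removes the only β-hydrogen, on the ring carbon next to oxygen, giving the exocyclic enol ether and erasing the relay stereocentre once it has set C4.

Step 13
Reactants: 20 tert-butyl{[(3R,6R)-6-[(E)-heptadec-12-en-1-yl]-6-methoxy-2-methylidene-3,6-dihydro-2H-pyran-3-yl]oxy}dimethylsilane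
Product: 23 (2R,5R)-2-[(tert-butyldimethylsilyl)oxy]-5-[(E)-heptadec-12-en-1-yl]-5-hydroxycyclohex-3-en-1-one, via hemiketal organomercurial 21 (not isolated), via open-chain mercurio enedione 22 (not isolated)
Conditions: Hg(OCOCF3)2 (5 mol%), acetone/H2O (3:1), 0 °C → rt; crude 23 taken at once into step 14
Reagents that add atoms: water, O
Why: Proposed new method: divalent mercury should add to the electron-rich exocyclic enol ether (much faster than to the isolated E-alkene, the ring alkene or the ketal), water adds at C5 to give hemiketal 21, and collapse to the C5 ketone frees the ring oxygen on C1 as a methyl hemiketal that loses methanol, so that the chain ketone appears as a Z-enone with mercury on C6 (22). The α-mercurio ketone reacts as a mercury enolate and adds through C6 to the C1 carbonyl, a 6-(enolendo)-exo-trig aldol closure of the cyclohexene ring and the only six-membered mode available (attack at C3 would make a cyclobutane), after which protonolysis of the O–Hg bond returns the catalyst. The closest known reaction type is the Ferrier carbocyclisation of 6-deoxyhex-5-enopyranosides under Hg(OCOCF3)2 or PdCl2 catalysis, in which C1 is an aldehyde; the untested element here is a conjugated ketone as acceptor. The new C1 stereocentre is controlled by the C4 stereocentre: in the half-chair transition state the C4 silyloxy group and the C17 chain on C1 both sit pseudoequatorial, which places the C1 oxygen pseudoaxial and cis to the C4 oxygen (1R), and reversibility of the aldol should let the ring settle on this isomer. The step needs C–C bond formation to outrun protodemercuration, Z-to-E isomerisation and dehydration, and the substrate secures this by holding C6 and C1 cis across the former ring alkene, while the near-neutral medium and immediate reduction in step 14 protect the β,γ-unsaturated aldol.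

Step 14
Reactants: 23 (2R,5R)-2-[(tert-butyldimethylsilyl)oxy]-5-[(E)-heptadec-12-en-1-yl]-5-hydroxycyclohex-3-en-1-one
Product: 24 (1R,4R,5R)-4-[(tert-butyldimethylsilyl)oxy]-1-[(E)-heptadec-12-en-1-yl]cyclohex-2-ene-1,5-diol
Conditions: Me4NBH(OAc)3, MeCN/AcOH (1:1), −30 °C
Reagents that add atoms: none
Why: Evans–Saksena hydroxyl-directed reduction, in which the pseudoaxial tertiary C1 hydroxyl exchanges onto boron and delivers hydride to the same face of the C5 ketone, so the new C5 hydroxyl should be anti to C1–OH and trans to the C4 silyloxy group (5R), and the cold, fast reduction forestalls olefin migration.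

Step 15
Reactants: 24 (1R,4R,5R)-4-[(tert-butyldimethylsilyl)oxy]-1-[(E)-heptadec-12-en-1-yl]cyclohex-2-ene-1,5-diol
Product: 25 (1R,4R,5R)-1-[(E)-heptadec-12-en-1-yl]cyclohex-2-ene-1,4,5-triol
Conditions: Bu4NF, THF, 0 °C → rt
Reagents that add atoms: none
Why: Fluoride-mediated silyl ether cleavage should release the C4 hydroxyl without affecting the tertiary allylic alcohol or either alkene.

**Compound list**

1 | 1-hexyne | CCCCC#C | starting material
2 | 11-bromoundecan-1-ol | OCCCCCCCCCCCBr | starting material
3 | hex-1-ynyllithium | CCCCC#C[Li] | intermediate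
4 | heptadec-12-yn-1-ol | CCCCC#CCCCCCCCCCCCO | intermediate
5 | (E)-heptadec-12-en-1-ol | CCCC/C=C/CCCCCCCCCCCO | intermediate
6 | (E)-1-bromoheptadec-12-ene | CCCC/C=C/CCCCCCCCCCCBr | intermediate
7 | furan | c1ccoc1 | starting material
8 | 2-lithiofuran | [Li]c1ccco1 | intermediate
9 | 2-[(E)-heptadec-12-en-1-yl]furan | CCCC/C=C/CCCCCCCCCCCc1ccco1 | intermediate
10 | 2-chloro-N-methoxy-N-methylacetamide | CON(C)C(=O)CCl | starting material
11 | {5-[(E)-heptadec-12-en-1-yl]furan-2-yl}lithium | CCCC/C=C/CCCCCCCCCCCc1ccc([Li])o1 | intermediate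
12 | 2-chloro-1-{5-[(E)-heptadec-12-en-1-yl]furan-2-yl}ethan-1-one | CCCC/C=C/CCCCCCCCCCCc1ccc(o1)C(=O)CCl | intermediate
13 | (1R)-2-chloro-1-{5-[(E)-heptadec-12-en-1-yl]furan-2-yl}ethan-1-ol | CCCC/C=C/CCCCCCCCCCCc1ccc(o1)[C@@H](O)CCl | intermediate
14 | (2R,4Z,18E)-1-chloro-2-hydroxytricosa-4,18-diene-3,6-dione | CCCC/C=C/CCCCCCCCCCCC(=O)/C=C\C(=O)[C@@H](O)CCl | intermediate
15 | (2R)-2-(chloromethyl)-6-[(E)-heptadec-12-en-1-yl]-6-hydroxy-2H-pyran-3(6H)-one (C6 epimers) | CCCC/C=C/CCCCCCCCCCCC1(O)C=CC(=O)[C@H](CCl)O1 | intermediate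
16 | (2R,6R)-2-(chloromethyl)-6-[(E)-heptadec-12-en-1-yl]-6-methoxy-2H-pyran-3(6H)-one | CCCC/C=C/CCCCCCCCCCC[C@]1(OC)C=CC(=O)[C@H](CCl)O1 | intermediate
17 | (2R,3R,6R)-2-(chloromethyl)-6-[(E)-heptadec-12-en-1-yl]-6-methoxy-3,6-dihydro-2H-pyran-3-ol | CCCC/C=C/CCCCCCCCCCC[C@]1(OC)C=C[C@@H](O)[C@H](CCl)O1 | intermediate
18 | tert-butyl{[(2R,3R,6R)-2-(chloromethyl)-6-[(E)-heptadec-12-en-1-yl]-6-methoxy-3,6-dihydro-2H-pyran-3-yl]oxy}dimethylsilane | CCCC/C=C/CCCCCCCCCCC[C@]1(OC)C=C[C@@H](O[Si](C)(C)C(C)(C)C)[C@H](CCl)O1 | intermediate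
19 | tert-butyl{[(2R,3R,6R)-6-[(E)-heptadec-12-en-1-yl]-2-(iodomethyl)-6-methoxy-3,6-dihydro-2H-pyran-3-yl]oxy}dimethylsilane | CCCC/C=C/CCCCCCCCCCC[C@]1(OC)C=C[C@@H](O[Si](C)(C)C(C)(C)C)[C@H](CI)O1 | intermediate
20 | tert-butyl{[(3R,6R)-6-[(E)-heptadec-12-en-1-yl]-6-methoxy-2-methylidene-3,6-dihydro-2H-pyran-3-yl]oxy}dimethylsilane | CCCC/C=C/CCCCCCCCCCC[C@]1(OC)C=C[C@@H](O[Si](C)(C)C(C)(C)C)C(=C)O1 | intermediate
21 | {[(3R,6R)-3-[(tert-butyldimethylsilyl)oxy]-6-[(E)-heptadec-12-en-1-yl]-2-hydroxy-6-methoxy-3,6-dihydro-2H-pyran-2-yl]methyl}mercury trifluoroacetate | CCCC/C=C/CCCCCCCCCCC[C@]1(OC)C=C[C@@H](O[Si](C)(C)C(C)(C)C)C(O)(C[Hg]OC(=O)C(F)(F)F)O1 | intermediate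
22 | [(3R,4Z,18E)-3-[(tert-butyldimethylsilyl)oxy]-2,6-dioxotricosa-4,18-dien-1-yl]mercury trifluoroacetate | CCCC/C=C/CCCCCCCCCCCC(=O)\C=C/[C@@H](O[Si](C)(C)C(C)(C)C)C(=O)C[Hg]OC(=O)C(F)(F)F | intermediate
23 | (2R,5R)-2-[(tert-butyldimethylsilyl)oxy]-5-[(E)-heptadec-12-en-1-yl]-5-hydroxycyclohex-3-en-1-one | CCCC/C=C/CCCCCCCCCCC[C@]1(O)C=C[C@@H](O[Si](C)(C)C(C)(C)C)C(=O)C1 | intermediate
24 | (1R,4R,5R)-4-[(tert-butyldimethylsilyl)oxy]-1-[(E)-heptadec-12-en-1-yl]cyclohex-2-ene-1,5-diol | CCCC/C=C/CCCCCCCCCCC[C@]1(O)C=C[C@@H](O[Si](C)(C)C(C)(C)C)[C@H](O)C1 | intermediate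
25 | (1R,4R,5R)-1-[(E)-heptadec-12-en-1-yl]cyclohex-2-ene-1,4,5-triol | CCCC/C=C/CCCCCCCCCCC[C@]1(O)C=C[C@@H](O)[C@H](O)C1 | target

**Step count and risks**

Total step count: 15. Longest linear sequence: 15 steps (steps 1–15 from 1-hexyne and 11-bromoundecan-1-ol; furan and the Weinreb amide enter at steps 4 and 5).

Steps most likely to fail:

1. Step 13 (the proposed new method). Addition of the C6 mercury enolate to the conjugated, less electrophilic C1 ketone may be slower than protonolysis of the C–Hg bond, so the ring would not close and the open-chain Z-enedione would isomerise or dehydrate. The fallback uses known chemistry and makes the enolate stoichiometrically and regiospecifically. It sets out from 20: iodohydration of the enol ether (NIS, NaHCO3, THF/H2O, 0 °C), with collapse of the C5 hemiketal and loss of methanol, should give the α-iodo ketone (3R,4Z,18E)-3-[(tert-butyldimethylsilyl)oxy]-1-iodotricosa-4,18-diene-2,6-dione F1. Treatment with SmI2 (2.2 equiv, THF, −78 °C) reduces the C–I bond far faster than the enone and generates a trivalent samarium enolate at C6, which should close onto the Lewis-acid-activated C1 ketone in an intramolecular Reformatsky-type aldol under the same C4-controlled half-chair preference. The fallback comes back to the route at 23.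

2. Step 11. Iodide displacement at the β-oxygenated, β-branched primary chloride may be so slow that the allylic ketal or the silyl ether degrades on prolonged heating. The fallback replaces halide exchange and base elimination by a selenoxide elimination and sets out from 18: the far more nucleophilic selenolate (PhSeSePh, NaBH4, EtOH/THF, 50 °C) should give the selenide tert-butyl{[(2R,3R,6R)-6-[(E)-heptadec-12-en-1-yl]-6-methoxy-2-[(phenylselanyl)methyl]-3,6-dihydro-2H-pyran-3-yl]oxy}dimethylsilane F2. Oxidation with mCPBA (1.0 equiv, CH2Cl2, −78 °C) gives the selenoxide tert-butyl{[(2R,3R,6R)-6-[(E)-heptadec-12-en-1-yl]-6-methoxy-2-[(phenylseleninyl)methyl]-3,6-dihydro-2H-pyran-3-yl]oxy}dimethylsilane F3, which is not isolated. Warming with i-Pr2NH in toluene at 80 °C should bring about syn-elimination toward the only β-hydrogen. The fallback comes back to the route at 20, bypassing 19 and step 12.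

3. Step 14. Ligand exchange of the hindered tertiary C1 hydroxyl onto boron may be slow, so that external hydride attack on the wrong C5 face, or acid-promoted olefin migration and dehydration of the aldol, competes. The fallback accepts the opposite facial selectivity and corrects it by inversion; it sets out from 23. The bulky hydride LiBH(s-Bu)3 (THF, −78 °C) should attack anti to the pseudoaxial C1 hydroxyl and give the 5-epimer (1R,4R,5S)-4-[(tert-butyldimethylsilyl)oxy]-1-[(E)-heptadec-12-en-1-yl]cyclohex-2-ene-1,5-diol F4. Mitsunobu inversion of the secondary axial alcohol (4-nitrobenzoic acid, PPh3, DIAD, toluene, 0 °C; the tertiary alcohol does not react) should give (1R,2R,5R)-2-[(tert-butyldimethylsilyl)oxy]-5-[(E)-heptadec-12-en-1-yl]-5-hydroxycyclohex-3-en-1-yl 4-nitrobenzoate F5. Methanolysis (K2CO3, MeOH, 0 °C) then comes back to the route at 24.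

**Further compounds**

F1 | step 13 | (3R,4Z,18E)-3-[(tert-butyldimethylsilyl)oxy]-1-iodotricosa-4,18-diene-2,6-dione | CCCC/C=C/CCCCCCCCCCCC(=O)\C=C/[C@@H](O[Si](C)(C)C(C)(C)C)C(=O)CI
F2 | step 11 | tert-butyl{[(2R,3R,6R)-6-[(E)-heptadec-12-en-1-yl]-6-methoxy-2-[(phenylselanyl)methyl]-3,6-dihydro-2H-pyran-3-yl]oxy}dimethylsilane | CCCC/C=C/CCCCCCCCCCC[C@]1(OC)C=C[C@@H](O[Si](C)(C)C(C)(C)C)[C@H](C[Se]c2ccccc2)O1
F3 | step 11 | tert-butyl{[(2R,3R,6R)-6-[(E)-heptadec-12-en-1-yl]-6-methoxy-2-[(phenylseleninyl)methyl]-3,6-dihydro-2H-pyran-3-yl]oxy}dimethylsilane | CCCC/C=C/CCCCCCCCCCC[C@]1(OC)C=C[C@@H](O[Si](C)(C)C(C)(C)C)[C@H](C[Se](=O)c2ccccc2)O1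
F4 | step 14 | (1R,4R,5S)-4-[(tert-butyldimethylsilyl)oxy]-1-[(E)-heptadec-12-en-1-yl]cyclohex-2-ene-1,5-diol | CCCC/C=C/CCCCCCCCCCC[C@]1(O)C=C[C@@H](O[Si](C)(C)C(C)(C)C)[C@@H](O)C1
F5 | step 14 | (1R,2R,5R)-2-[(tert-butyldimethylsilyl)oxy]-5-[(E)-heptadec-12-en-1-yl]-5-hydroxycyclohex-3-en-1-yl 4-nitrobenzoate | CCCC/C=C/CCCCCCCCCCC[C@]1(O)C=C[C@@H](O[Si](C)(C)C(C)(C)C)[C@H](OC(=O)c2ccc(cc2)[N+](=O)[O-])C1
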